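The L in this flask goes slowly, over 12 h, while Q settles between J and L within 0.755 h, far sooner than the run, so Q is what we freeze.

    Q ⇌ J, rate k1*([Q] - [J]/K1) per volume of the first phase (K1 = 2.61, k1 = 2.66 × 10⁻⁴ s⁻¹)
    L + Q → L.Q (k2 = 5.33 × 10⁻⁴ L mol⁻¹ s⁻¹)
    Q + L.Q → Q.L.Q (k3 = 8.19 × 10⁻⁵ L mol⁻¹ s⁻¹)
    L.Q ⇌ E (K4 = 0.32, k4 = 4.45 × 10⁻⁵ s⁻¹)
    2 L → L2 (k5 = 3.36 × 10⁻⁵ L mol⁻¹ s⁻¹)
    Q ⇌ X (K6 = 0.54, k6 = 1.85 × 10⁻⁵ s⁻¹)

L 0.20 M; J 1.50 equiv; time 12 h; volume of the second phase over the first 1.0

- a species is counted by the L in it: one L2 counts as two
- two of one species on the left: rate k times its square, two consumed each time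
- in the second phase: J; everything else is in the first
- charges count per volume of the first phase; a concentration in a rate is the amount of a species over the volume of its own phase; every rate counts per litre of the first phase
- run time (flask): 12 h

* the L.Q standing at 12 h, as a percentage of the L charged
* the change that raises the amount of L.Q at 12 h, in percent of the L charged most ("none" if none brings more than 2 percentage points) (noon / dawn / none)
* amount of L.Q at 12 h, in percent of the L charged, after noon

- noon: doubling the amount of J, all else as stated
- dawn: doubling the transfer coefficient of step 1, all else as stated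

Since Q settles sooner than the run lasts, we balance its supply from J against its loss to the main step L + Q, with equal volumes. The pool of Q and J then gives Q one part in 4.13 at the moment when 0.5 of the L is gone. We take 0.5 equivalent out of the pool for that moment, setting the Q held in X against the L that went to L2 without using Q, and this gives 24.2 % of the L charged, the frozen Q, a constant level that makes the main step pseudo-first-order.

By itself the main step runs through 1.11 time constants and converts 67.2 % of the L. The loss to L2, which starts at 0.521 of the main rate, brings that down to 57.6 %. The equilibrium with E relaxes in 1.05 h, far sooner than the run, so we keep one part in 1.32 as L.Q, which is 43.6 %. Further Q on L.Q, counted over 0.5 of the run, leaves 40.9 %, our figure for y.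

The same chain after noon starts from a frozen Q of 60.5 % and gives 55.2 %. After dawn it starts from 25.8 % and gives 42.3 %, so we choose noon.

The forecast, reasoning that “L.Q and E also equilibrate quickly”, gives 39.5 %, noon and 50 %, lower than our figures on y and after noon.

The flask gives 40.5 %, and 50.6 % after noon, which gains 10 percentage points against 1.7 points for dawn; at 6.00 h, with 45.7 % of its L left, its Q read 24.7 % of the L charged, beside the frozen 24.2 %. For the neighbour charged with 0.080 M of L, the frozen Q comes to 26.2 % of its own charge and the chain gives 25.9 %. That neighbour read Q at 26.0 % of its charge and L.Q at 28.3 %, with 50 % of its L left.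

Its constants were drawn at random within sensible limits, and the outcome is calculated.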